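## Analysis of the target

Compound 24 is a depside: two benzene rings joined only by an aryl ester between the carbonyl carbon on C1 of ring A and the oxygen on C4 of ring B, with no further ring and no stereocentre. Each ring is a 5-alkylresorcinol with a carbonyl carbon between the alkyl chain and one oxygen: ring A has the free hydroxyl on C2, the methoxy group on C4 and the heptyl chain on C6, while ring B has the free carboxylic acid on C1, a methoxy group on C2, the ester oxygen on C4 and the pentyl chain on C6. The two meta oxygens of each ring are therefore unlike, and in opposite senses: on ring A the oxygen ortho to the carbonyl is free and the para one is methylated, on ring B the ortho oxygen is methylated and the para one is acylated. The aryl ester is the fragile point, because its leaving phenol sits para to an electron-withdrawing carbon, so it behaves as an active ester towards bases and nucleophiles. The free acid is flanked by two ortho groups and shares the molecule with that ester, so it cannot be released late by saponification. The difficulty is regiochemical rather than skeletal: two meta oxygens must be told apart on each ring, each carbonyl must go to the correct one of three activated ring carbons, and the final unmasking must be neutral. The strategy rests on ring A without its carbonyl carbon, where C2–OH, C4–OMe and C6–heptyl alternate around the ring; that pattern maps onto a cyclobutenone plus an alkoxyalkyne, with bonds C2–C3, C4–C5 and C1–C2 made in one operation.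

## Retrosynthetic reasoning

**24 to 23.** The last bond cut is the benzyl–oxygen bond of a benzyl ether on the ring A C2 oxygen of acid 23. Hydrogenolysis is neutral, so the aryl ester and the free acid survive. The benzyl group is needed earlier to keep the ring A hydroxyl from interfering when the ring A acid is activated.

**23 to 22.** The ring B carboxyl is traced back to a formyl group in aldehyde 22. An ester on ring B would have to be removed next to the depside ester, whereas a chlorite oxidation creates the acid under mild acidic buffer. The formyl group also differentiates the ring B oxygens by chelation.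

**22 to 21.** The methyl–oxygen bond on the ring B C2 oxygen is cut, giving hydroxy aldehyde 21. It is placed after ester formation because at that stage the C2 hydroxyl is the only free one. The forward step has to alkylate a chelated phenol without disturbing the aryl ester.

**21 to 16 and 19.** The depside C(=O)–O bond is the convergent cut. It gives the ring A acid 16 and the ring B dihydroxy aldehyde 19. The forward reaction must acylate only the C4 hydroxyl of 19; the C2 hydroxyl is hydrogen-bonded to the formyl oxygen and is much less reactive.

**19 to 17.** The ring-to-formyl bond of 19 is cut back to olivetol 17. Electrophilic formylation of a 5-alkylresorcinol goes ortho to one hydroxyl and para to the other, which is the carbon next to the pentyl chain.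

**16 to 15, 14 and 13.** The carboxyl of 16 comes from the formyl group of 15 by chlorite oxidation, and 15 from salicylaldehyde 14 by O-benzylation. The bond between ring A C1 and the carbonyl carbon is cut in 14, giving phenol 13. An ortho-specific formylation is chosen so that the position para to the hydroxyl is excluded, and the more electron-rich of the two ortho carbons, the one para to methoxy, is the one required.

**13 to 5 and 8.** Phenol 13 is cut at C2–C3, C4–C5 and C1–C2 (target numbering) into 3-heptylcyclobutenone 5 and methoxyethyne 8. This is done here and not by alkylating a symmetric resorcinol, because the annulation delivers hydroxyl, methoxy and heptyl already placed and already unlike. The forward reaction has to orient the alkyne so that its oxygen ends meta to the new hydroxyl.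

**5 to 4, and 4 to 1 and 2.** Cyclobutenone 5 comes from the dichloro compound 4 by reductive dechlorination. Compound 4 is cut across the four-membered ring into non-1-yne 1 and dichloroketene 3, generated from trichloroacetyl chloride 2. The terminal alkyne fixes the chain on C3.

**8 to 6.** Methoxyethyne 8 comes from chloroacetal 6 by double elimination, through its sodium salt 7.

## Alternatives that were turned down

**Alternative 1:** Ring B is built as a cyclohexane-1,3-dione and aromatized later. The ring is cut between the carboxyl-bearing carbon and the pentyl-bearing carbon, and between the C2 carbonyl carbon and C3. In the forward key step dibenzyl malonate A2 adds to the beta carbon of (E)-non-3-en-2-one A3, and the methyl ketone enolate of the adduct then closes onto a malonate ester carbonyl to give benzyl 2,4-dioxo-6-pentylcyclohexane-1-carboxylate A1. Dehydrogenation of A1 would give benzyl 2,4-dihydroxy-6-pentylbenzoate A4.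

- For it: the carboxyl position is fixed by construction, with no aromatic substitution to control, and the benzyl ester arrives in place from A2, so the route would end in one global hydrogenolysis with no late oxidation. On these two points it is stronger than the chosen route, which relies on formylation regiochemistry in steps 5 and 8 and on a late oxidation in step 11.
- Against it: the aromatization of the electron-rich dione ester A1 by halogenation and dehydrohalogenation invites ring halogenation. The alkoxide base used for the addition to A3 must match the benzyl esters of A2, or transesterification follows. A4 still carries two free oxygens that have to be differentiated by chelation, exactly as 19 does. Above all the alternative spends its key step on the ring that 17 already supplies commercially, and ring A would need a second run plus a selective O-methylation.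
- Comparison: the chosen strategy offers instead a ring A whose oxygens are unlike from the moment the ring forms, reached at the aromatic oxidation level without an oxidant.

**Alternative 2:** Ring A is cut at both the C6–heptyl bond and the C1–carboxyl bond, made together on an aryne. In the forward key step heptyllithium A8 lithiates 1-fluoro-3,5-dimethoxybenzene A6 next to fluorine, and loss of fluoride gives 3,5-dimethoxybenzyne A7. A second equivalent of A8 adds at the aryne carbon of A7 remote from the flanking methoxy group, and carboxylation of the resulting aryllithium gives 2-heptyl-4,6-dimethoxybenzoic acid A5. A chelation-directed demethylation of A5 ortho to the carboxyl would then free the ring A hydroxyl.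

- For it: it is by far the shortest access to the ring A acid, about three operations against seven in the chosen route, and the addition regiochemistry is dictated by stabilization of the aryl anion next to methoxy. On step economy it is clearly stronger.
- Against it: the ring hydrogen between the two methoxy groups of A6 is the classical acidic site, and lithiation there is a dead end that consumes base. The product aryllithium competes with A8 for A7, which leads to biaryl oligomers. A8 has to be prepared. The two oxygens of A5 emerge identical and are told apart only afterwards by a strong Lewis acid acting on a hindered acid.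
- Comparison: the alternative packs two difficult selectivities into one flask of polar organometallic chemistry. The chosen strategy offers a neutral thermal cascade whose regiochemistry follows from the polarity of the two partners, with hydroxyl and methoxy differentiated by construction.

**Alternative 3:** Ring B is cut at C1–C2 and C5–C6 into a diene and an alkynoate. In the forward key step benzyl oct-2-ynoate A10 and 1,1-dimethoxy-3-(trimethylsilyloxy)buta-1,3-diene A11 undergo a (4+2) cycloaddition. The adduct loses one alkoxy group and the silyl group and aromatizes to benzyl 4-hydroxy-2-methoxy-6-pentylbenzoate A9.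

- For it: A9 is the fully differentiated ring B partner, with methoxy ortho, a free hydroxyl para and the benzyl ester in place. It would replace steps 8, 10 and 11 and allow a single final hydrogenolysis. For ring B this is more elegant than the chosen route.
- Against it: a 3-alkyl alkynoate such as A10 is a sluggish dienophile, because the chain is both a donor and a steric block at a bond-forming carbon. The long heating needed is poorly tolerated by the acid- and heat-sensitive ketene acetal A11. Both A10 and A11 must be made, so the step saving largely disappears. Ring A is left unsolved, and its oxygen pattern is the reverse of what A11 delivers.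
- Comparison: the chosen strategy puts its ring-forming step on the harder ring A and takes ring B from 17 by three simple operations.

Key step: step 4

Remark: methoxyethyne is treated as a reagent that must be made and used fresh (step 3). Compound 24 has no stereocentre, so configuration matters only in the transient dienylketene 11.

## Route

Step 1
Reactants: 1 non-1-yne; 2 trichloroacetyl chloride
Product: 4 4,4-dichloro-3-heptylcyclobut-2-en-1-one, via dichloroketene 3 (not isolated)
Conditions: Zn–Cu couple, Et2O–DME, slow addition of 2, rt to reflux
Reagents that add atoms: none
Why: Zinc removes chlorine from 2 to give dichloroketene 3, which adds to the terminal alkyne in a thermal (2+2) cycloaddition; the electrophilic ketene carbon bonds to the terminal alkyne carbon, so the chain ends on C3 next to the CCl2 group. This is the standard dichloroketene–alkyne route to 3-alkyl-4,4-dichlorocyclobutenones.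

Step 2
Reactants: 4 4,4-dichloro-3-heptylcyclobut-2-en-1-one
Product: 5 3-heptylcyclobut-2-en-1-one
Conditions: Zn dust, AcOH, TMEDA, EtOH, 0 °C to rt
Reagents that add atoms: none
Why: Reductive dehalogenation with zinc in buffered acetic acid removes both alpha chlorines one after the other by electron transfer and protonation, and TMEDA tempers the acidity so that the enone and the strained ring survive. The method is established for 3-alkyl analogues.

Step 3
Reactants: 6 2-chloro-1,1-dimethoxyethane (chloroacetaldehyde dimethyl acetal)
Product: 8 methoxyethyne, via sodium methoxyethynide 7 (not isolated)
Conditions: NaNH2 (3 equiv), liquid NH3, −33 °C; evaporate NH3; cold saturated aq NaCl, −20 °C; distil into cold toluene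
Reagents that add atoms: none
Why: Two base-induced eliminations with NaNH2, first of methanol and then of hydrogen chloride, give the alkynyl ether, which is held as its sodium salt 7 until a cold aqueous quench releases 8. The volatile product is distilled straight into toluene and used at once; this is a standard preparation of the ynol ether.

Step 4
Reactants: 5 3-heptylcyclobut-2-en-1-one; 8 methoxyethyne
Product: 13 3-heptyl-5-methoxyphenol, via vinylketene 9 (not isolated), via alkenylcyclobutenone 10 (not isolated), via dienylketene 11 (not isolated), via cyclohexadienone 12 (not isolated)
Conditions: 8 (2–3 equiv), toluene, sealed tube, 80 °C, then 140 °C; then K2CO3, MeOH, rt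
Reagents that add atoms: none
Why: This is a Danheiser benzannulation, the closest known reaction type being the thermal union of 3-alkylcyclobutenones with alkoxyalkynes. Heating opens 5 by a reversible 4-electron conrotatory electrocyclic reaction to vinylketene 9. The ketene C=C of 9 adds across 8 in a polar, asynchronous (2+2) cycloaddition in which the unsubstituted, nucleophilic alkyne carbon attacks the central ketene carbon, giving 10. A second 4-electron opening of 10 gives dienylketene 11, and because this opening is reversible the isomer with ketene and alkenyl termini cis about the new C=C is drained off. Ring A closes by a thermal 6-electron disrotatory electrocyclization of 11, ketene carbon onto the terminal methylene, to dienone 12, which tautomerizes irreversibly to phenol 13. No stereocentre is created. The selectivity needed is the orientation of the alkyne: the oxygen of the ynol ether makes its CH carbon the nucleophile, which places OMe meta to the new OH, while the heptyl position is fixed by the cyclobutenone carbon that carries it. Excess 8 keeps 9 from dimerizing or acylating the product, the closing methanolysis cleaves any phenol that has been O-acylated, and the methyl group of 8 has no hydrogen beta to oxygen, so the retro-ene fragmentation to ketene and ethene that limits ethoxyethyne at this temperature cannot occur.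

Step 5
Reactants: 13 3-heptyl-5-methoxyphenol
Product: 14 2-heptyl-6-hydroxy-4-methoxybenzaldehyde
Conditions: MgCl2, Et3N, (CH2O)n, THF, reflux; aq HCl work-up
Reagents that add atoms: formaldehyde (as paraformaldehyde), C=O
Why: In this MgCl2-mediated ortho-formylation (Casnati–Skattebøl) the phenoxide bound to magnesium delivers formaldehyde to an ortho carbon through a six-membered transition state, and the resulting benzylic alkoxide is oxidized by a second formaldehyde through hydride transfer, so only carbons ortho to OH can react. Of the two ortho carbons, the one para to OMe and next to heptyl is the more electron-rich; the carbon between the two oxygens is the site electrophiles avoid in resorcinol monoethers.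

Step 6
Reactants: 14 2-heptyl-6-hydroxy-4-methoxybenzaldehyde
Product: 15 2-(benzyloxy)-6-heptyl-4-methoxybenzaldehyde
Conditions: BnBr, K2CO3, DMF, 60 °C
Reagents that add atoms: benzyl bromide, BrCc1ccccc1
Why: Williamson etherification of the chelated phenol in a dipolar aprotic solvent. The benzyl ether keeps the hydroxyl out of the later acid activation and is removable by neutral hydrogenolysis.

Step 7
Reactants: 15 2-(benzyloxy)-6-heptyl-4-methoxybenzaldehyde
Product: 16 2-(benzyloxy)-6-heptyl-4-methoxybenzoic acid
Conditions: NaClO2, NaH2PO4, 2-methyl-2-butene, t-BuOH–THF–H2O, rt
Reagents that add atoms: sodium chlorite, [Na+].[O-]Cl=O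
Why: Pinnick (Lindgren–Kraus) oxidation converts hindered, electron-rich aryl aldehydes to acids under mildly acidic buffer. The alkene scavenges hypochlorous acid, so the activated ring is not chlorinated.

Step 8
Reactants: 17 olivetol (5-pentylbenzene-1,3-diol)
Product: 19 2,4-dihydroxy-6-pentylbenzaldehyde, via aryl iminium chloride 18 (not isolated)
Conditions: POCl3, DMF, 0 °C to rt; then H2O, 60 °C
Reagents that add atoms: N,N-dimethylformamide, CN(C)C=O; water, O
Why: In this Vilsmeier–Haack formylation the chloroiminium ion attacks the ring carbon that is ortho to one hydroxyl and para to the other, next to the pentyl chain, rather than the carbon between the two hydroxyls. Iminium salt 18 is hydrolysed on aqueous work-up; the selectivity is established for 5-alkylresorcinols.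

Step 9
Reactants: 16 2-(benzyloxy)-6-heptyl-4-methoxybenzoic acid; 19 2,4-dihydroxy-6-pentylbenzaldehyde
Product: 21 4-formyl-3-hydroxy-5-pentylphenyl 2-(benzyloxy)-6-heptyl-4-methoxybenzoate, via mixed trifluoroacetic anhydride 20 (not isolated)
Conditions: (CF3CO)2O, toluene, rt
Reagents that add atoms: none
Why: This is the standard depside esterification: the anhydride converts 16 into mixed anhydride 20, which transfers the hindered aroyl group to a phenol oxygen without added base. The C4 hydroxyl of 19 reacts because the C2 hydroxyl is tied up in a hydrogen bond to the formyl oxygen and is flanked by the formyl group.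

Step 10
Reactants: 21 4-formyl-3-hydroxy-5-pentylphenyl 2-(benzyloxy)-6-heptyl-4-methoxybenzoate
Product: 22 4-formyl-3-methoxy-5-pentylphenyl 2-(benzyloxy)-6-heptyl-4-methoxybenzoate
Conditions: MeI, K2CO3, DMF, rt
Reagents that add atoms: iodomethane, CI
Why: Williamson methylation of the only free, chelated phenol. The aryl ester carbonyl is flanked by benzyloxy and heptyl groups, which shield it from phenoxide and carbonate under anhydrous conditions.

Step 11
Reactants: 22 4-formyl-3-methoxy-5-pentylphenyl 2-(benzyloxy)-6-heptyl-4-methoxybenzoate
Product: 23 4-{[2-(benzyloxy)-6-heptyl-4-methoxybenzoyl]oxy}-2-methoxy-6-pentylbenzoic acid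
Conditions: NaClO2, NaH2PO4, 2-methyl-2-butene, t-BuOH–THF–H2O, rt
Reagents that add atoms: sodium chlorite, [Na+].[O-]Cl=O
Why: Pinnick oxidation turns the formyl placeholder into the ring B carboxylic acid. The buffered, non-nucleophilic medium leaves the aryl ester and the benzyl ether untouched.

Step 12
Reactants: 23 4-{[2-(benzyloxy)-6-heptyl-4-methoxybenzoyl]oxy}-2-methoxy-6-pentylbenzoic acid
Product: 24 4-[(2-heptyl-6-hydroxy-4-methoxybenzoyl)oxy]-2-methoxy-6-pentylbenzoic acid
Conditions: H2 (1 atm), Pd/C, EtOAc, rt
Reagents that add atoms: none
Why: Catalytic hydrogenolysis of the benzyl aryl ether under neutral conditions frees the ring A hydroxyl. The aryl ester, the acid and the methyl ethers are inert to it.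

## Compound list

1 | non-1-yne | C#CCCCCCCC | starting material
2 | trichloroacetyl chloride | O=C(Cl)C(Cl)(Cl)Cl | starting material
3 | dichloroketene | O=C=C(Cl)Cl | intermediate
4 | 4,4-dichloro-3-heptylcyclobut-2-en-1-one | CCCCCCCC1=CC(=O)C1(Cl)Cl | intermediate
5 | 3-heptylcyclobut-2-en-1-one | CCCCCCCC1=CC(=O)C1 | intermediate
6 | 2-chloro-1,1-dimethoxyethane (chloroacetaldehyde dimethyl acetal) | COC(CCl)OC | starting material
7 | sodium methoxyethynide | [Na+].[C-]#COC | intermediate
8 | methoxyethyne | COC#C | intermediate
9 | 3-methylidenedec-1-en-1-one (vinylketene) | O=C=CC(=C)CCCCCCC | intermediate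
10 | 3-methoxy-4-(non-1-en-2-yl)cyclobut-2-en-1-one (racemic, configuration irrelevant) | COC1=CC(=O)C1C(=C)CCCCCCC | intermediate
11 | (3E)-3-methoxy-5-methylidenedodeca-1,3-dien-1-one (dienylketene, ketene and alkenyl termini cis) | O=C=C/C(OC)=C\C(=C)CCCCCCC | intermediate
12 | 5-heptyl-3-methoxycyclohexa-2,4-dien-1-one | O=C1C=C(OC)C=C(CCCCCCC)C1 | intermediate
13 | 3-heptyl-5-methoxyphenol | CCCCCCCc1cc(O)cc(OC)c1 | intermediate
14 | 2-heptyl-6-hydroxy-4-methoxybenzaldehyde | CCCCCCCc1cc(OC)cc(O)c1C=O | intermediate
15 | 2-(benzyloxy)-6-heptyl-4-methoxybenzaldehyde | CCCCCCCc1cc(OC)cc(OCc2ccccc2)c1C=O | intermediate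
16 | 2-(benzyloxy)-6-heptyl-4-methoxybenzoic acid | CCCCCCCc1cc(OC)cc(OCc2ccccc2)c1C(=O)O | intermediate
17 | olivetol (5-pentylbenzene-1,3-diol) | CCCCCc1cc(O)cc(O)c1 | starting material
18 | N-[(2,4-dihydroxy-6-pentylphenyl)methylidene]-N-methylmethanaminium chloride | CCCCCc1cc(O)cc(O)c1C=[N+](C)C.[Cl-] | intermediate
19 | 2,4-dihydroxy-6-pentylbenzaldehyde | CCCCCc1cc(O)cc(O)c1C=O | intermediate
20 | 2-(benzyloxy)-6-heptyl-4-methoxybenzoic trifluoroacetic anhydride | CCCCCCCc1cc(OC)cc(OCc2ccccc2)c1C(=O)OC(=O)C(F)(F)F | intermediate
21 | 4-formyl-3-hydroxy-5-pentylphenyl 2-(benzyloxy)-6-heptyl-4-methoxybenzoate | CCCCCCCc1cc(OC)cc(OCc2ccccc2)c1C(=O)Oc1cc(CCCCC)c(C=O)c(O)c1 | intermediate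
22 | 4-formyl-3-methoxy-5-pentylphenyl 2-(benzyloxy)-6-heptyl-4-methoxybenzoate | CCCCCCCc1cc(OC)cc(OCc2ccccc2)c1C(=O)Oc1cc(CCCCC)c(C=O)c(OC)c1 | intermediate
23 | 4-{[2-(benzyloxy)-6-heptyl-4-methoxybenzoyl]oxy}-2-methoxy-6-pentylbenzoic acid | CCCCCCCc1cc(OC)cc(OCc2ccccc2)c1C(=O)Oc1cc(CCCCC)c(C(=O)O)c(OC)c1 | intermediate
24 | 4-[(2-heptyl-6-hydroxy-4-methoxybenzoyl)oxy]-2-methoxy-6-pentylbenzoic acid | CCCCCCCc1cc(OC)cc(O)c1C(=O)Oc1cc(CCCCC)c(C(=O)O)c(OC)c1 | target

## Step count and uncertain steps

Total step count: 12. Longest linear sequence: 10 steps (steps 1, 2, 4, 5, 6, 7, 9, 10, 11 and 12, from non-1-yne). Steps 3 and 8 are one-step side branches.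

**Step 4 (key step).** The most likely failure is loss of the alkyne partner before it captures the vinylketene, through its volatility or its polymerization. The ketene then dimerizes or acylates the phenol already formed, and the cascade may also stall at the alkenylcyclobutenone stage. The fallback sets out from 5 and comes back at 13. Compound 5 is heated with the non-volatile silyl ynol ether (triisopropylsilyloxy)ethyne, C#CO[Si](C(C)C)(C(C)C)C(C)C, in the known silyloxyalkyne variant of the benzannulation, which should give 3-heptyl-5-[(triisopropylsilyl)oxy]phenol F1. O-Methylation of the free hydroxyl of F1 with MeI and K2CO3 in acetone gives (3-heptyl-5-methoxyphenoxy)tri(propan-2-yl)silane F2. Bu4NF in THF then removes the silyl group from F2 to give 13.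

**Step 5.** The risk is attack at the other ortho carbon, the one between the two oxygens, because both ortho sites are flanked and the preference rests only on the activating effect of the para methoxy group. The fallback sets out from 13 and comes back at 14. It gives up the oxygen differentiation for two steps and restores it by chelation. Methylation of 13 with MeI and K2CO3 gives symmetric 1-heptyl-3,5-dimethoxybenzene F3. Vilsmeier–Haack formylation of F3 (POCl3, DMF) should go to one of the two equivalent carbons next to the chain, each para to a methoxy group, and give 2-heptyl-4,6-dimethoxybenzaldehyde F4. BCl3 in CH2Cl2 at low temperature cleaves only the methyl ether of F4 that is ortho to the formyl group and gives 14.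

**Step 9.** The risks are acyl transfer to the chelated hydroxyl or to both hydroxyls, and slow transfer from the doubly ortho-substituted acid, which would leave the benzyl ether exposed to trifluoroacetic acid for a long time. The fallback sets out from 16 and comes back at 21. It moves the selectivity from hydrogen bonding to acidity. Acid 16 is converted with oxalyl chloride and catalytic DMF into 2-(benzyloxy)-6-heptyl-4-methoxybenzoyl chloride F5. F5 is added at 0 °C to 19 that has been treated with one equivalent of K2CO3 in acetone, so that only the more acidic, non-chelated C4 phenoxide is present and is acylated to 21.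

**Step 10.** The risk is cleavage or intermolecular transfer of the activated aryl ester by phenoxide or carbonate during the methylation. The fallback sets out from 19 and comes back at 22, so the methyl group is placed before the ester exists. Allyl bromide with K2CO3 in acetone alkylates the non-chelated hydroxyl of 19 to give 2-hydroxy-6-pentyl-4-(prop-2-en-1-yloxy)benzaldehyde F6. MeI and K2CO3 in DMF convert F6 into 2-methoxy-6-pentyl-4-(prop-2-en-1-yloxy)benzaldehyde F7. Pd(PPh3)4 (zerovalent palladium) with morpholine in THF removes the allyl group from F7 to give 4-hydroxy-2-methoxy-6-pentylbenzaldehyde F8. F8 is esterified with 16 under the conditions of step 9 to give 22 directly.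

## Further compounds

F1 | step 4 | 3-heptyl-5-[(triisopropylsilyl)oxy]phenol | CCCCCCCc1cc(O)cc(O[Si](C(C)C)(C(C)C)C(C)C)c1
F2 | step 4 | (3-heptyl-5-methoxyphenoxy)tri(propan-2-yl)silane | CCCCCCCc1cc(OC)cc(O[Si](C(C)C)(C(C)C)C(C)C)c1
F3 | step 5 | 1-heptyl-3,5-dimethoxybenzene | CCCCCCCc1cc(OC)cc(OC)c1
F4 | step 5 | 2-heptyl-4,6-dimethoxybenzaldehyde | CCCCCCCc1cc(OC)cc(OC)c1C=O
F5 | step 9 | 2-(benzyloxy)-6-heptyl-4-methoxybenzoyl chloride | CCCCCCCc1cc(OC)cc(OCc2ccccc2)c1C(=O)Cl
F6 | step 10 | 2-hydroxy-6-pentyl-4-(prop-2-en-1-yloxy)benzaldehyde | CCCCCc1cc(OCC=C)cc(O)c1C=O
F7 | step 10 | 2-methoxy-6-pentyl-4-(prop-2-en-1-yloxy)benzaldehyde | CCCCCc1cc(OCC=C)cc(OC)c1C=O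
F8 | step 10 | 4-hydroxy-2-methoxy-6-pentylbenzaldehyde | CCCCCc1cc(O)cc(OC)c1C=O
A1 | alternative 1 | benzyl 2,4-dioxo-6-pentylcyclohexane-1-carboxylate (racemic, enolized, configuration irrelevant) | CCCCCC1CC(=O)CC(=O)C1C(=O)OCc1ccccc1
A2 | alternative 1 | dibenzyl malonate | O=C(CC(=O)OCc1ccccc1)OCc1ccccc1
A3 | alternative 1 | (E)-non-3-en-2-one | CCCCC/C=C/C(C)=O
A4 | alternative 1 | benzyl 2,4-dihydroxy-6-pentylbenzoate | CCCCCc1cc(O)cc(O)c1C(=O)OCc1ccccc1
A5 | alternative 2 | 2-heptyl-4,6-dimethoxybenzoic acid | CCCCCCCc1cc(OC)cc(OC)c1C(=O)O
A6 | alternative 2 | 1-fluoro-3,5-dimethoxybenzene | COc1cc(F)cc(OC)c1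
A7 | alternative 2 | 3,5-dimethoxybenzyne | COC1=CC(OC)=CC#C1
A8 | alternative 2 | heptyllithium | [Li]CCCCCCC
A9 | alternative 3 | benzyl 4-hydroxy-2-methoxy-6-pentylbenzoate | CCCCCc1cc(O)cc(OC)c1C(=O)OCc1ccccc1
A10 | alternative 3 | benzyl oct-2-ynoate | CCCCCC#CC(=O)OCc1ccccc1
A11 | alternative 3 | 1,1-dimethoxy-3-(trimethylsilyloxy)buta-1,3-diene | COC(OC)=CC(=C)O[Si](C)(C)C
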